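## The problem

The target **30** is a symmetrical diarylmethane. Two identical bibenzyl halves are joined by one CH2 group at C2 of each ring A. Each ring A carries the two-carbon chain to ring B at C1, the bridge at C2, a methyl ether at C3 and a free hydroxyl at C5, so the bridge carbon is flanked on both sides in both rings. There is no stereocentre, and the difficulty is regiochemical. The bridge must enter the one position between chain and methoxy group, and the two ring A oxygens must end as different groups although only their distance from the bridge tells them apart. The four free phenols are sensitive to oxidants and to base in air. The doubly activated diarylmethane can lose a benzyl cation after ipso-protonation, so strong acids and Lewis acids are excluded and the final unmasking must be neutral. The feature that invites a ring-forming key step is the sequence around one ring A: C5(OH), C4(H), C3(OMe), C2(bridge), C1(chain), C6(H). A vinylketene supplies C5 with its oxygen, C2 with its substituent, and C1 and C6; an alkoxyacetylene supplies C4 and C3 with the ether. A Danheiser benzannulation therefore delivers the resorcinol already as its monomethyl ether.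

## Retrosynthesis

**30 ⇒ 29.** Three benzyl–oxygen bonds are cut. Benzyl ethers are preferred to silyl or acetal groups because they survive organolithium reagents, LiAlH4 and base, and leave by neutral hydrogenolysis. Compound **29** has no alkene or stereocentre to interfere, and its fourth phenol is already free.

**29 ⇒ 21 + 24.** The second ring A is taken apart at C1–C2, C2–C3, C4–C5 and C5–C6. The neighbouring cut at the bridge–aryl bond would need a substitution on a ring with three nucleophilic positions. Building the ring fixes bridge, chain and both oxygens by construction. The precursors are the acyclic α-diazo enone **21** and methoxyacetylene **24**. The forward reaction needs the alkenyl group to migrate in the Wolff step, the ynol ether to add with its unsubstituted carbon to the ketene carbon, and light that the aryl ethers do not absorb.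

**21 ⇒ 18.** The diazo group is removed to the CH2 next to the carbonyl. Enone **18** has hydrogen on only one α-carbon, so activation as the trifluoroacetyl diketone **20** (through enolate **19**) and diazo transfer are regiochemically unambiguous.

**18 ⇒ 17 ⇒ 15 + 6.** The carbonyl–alkenyl bond is cut. Addition of alkenyllithium **16** (from bromide **6**) to aldehyde **15** gives allylic alcohol **17**, and oxidation gives **18**. The cut divides the molecule into the first ring A half and a four-carbon ring B piece. The carbinol centre of **17** is racemic and is erased on oxidation.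

**6 ⇒ 3 + 4.** The CH2–CH2 bond of the bromobutene is cut to Grignard reagent **5** (from chloride **3**) and 2,3-dibromopropene **4**. Direct and allylic-transposed substitution give the same product.

**15 ⇒ 13 ⇒ 12 ⇒ 11.** The aldehyde is cut between the benzylic carbon and a two-carbon unit, an acetaldehyde enolate equivalent alkylated by chloride **13** (through hydrazone **14**). This homologation needs no alkene reduction that could endanger the benzyl ethers. Chloride **13** comes from alcohol **12** and this from ester **11**, so the ester carbon becomes the bridge.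

**11 ⇒ 9 + 3.** The bibenzyl CH2–CH2 bond is cut to the laterally lithiated toluate **10** (from **9**) and chloride **3**. One C–C bond installs ring B on the methyl group, and the ester both activates that methyl and is the future bridge carbon.

**9 ⇒ 8 ⇒ 7; 3 ⇒ 2 ⇒ 1; 24 ⇒ 22.** Methyl orsellinate **7** carries the ring A pattern ready-made, and its two hydroxyls differ by chelation to the ester, so benzylation (to **8**) and methylation (to **9**) can be done in sequence. Chloride **3** comes from benzylvanillin **1** through alcohol **2**. Methoxyacetylene **24** comes from chloroacetal **22** through acetylide **23**.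

## Roads not taken

**Alternative 1:** The cut is at both chain–ring B bonds. A bis(N-acyloxyphthalimide) A2 would be coupled twice with the silyl-protected 4-iodoguaiacol A3 under cathodic nickel catalysis to give the tetrasilyl ether A1, and fluoride would then free 30.
- Merits: the coupling of primary redox-active esters with aryl iodides is well established, both bonds form in one operation, and the end game is mild.
- Weak points: the step leaves the real difficulty untouched. A2 already contains the tetra-ortho-substituted diarylmethane with differentiated oxygens and both acid chains. Each molecule must couple twice with an electron-rich aryl iodide, so mono-coupling and simple reduction of the radical are the likely leaks.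
- Comparison: this road is more convergent in its last stage and needs no photochemistry. The chosen plan sets against it that ring B enters early by plain alkylation, and that its key step is spent on the crowded ring A.

**Alternative 2:** The cut goes through both rings A. Tetraester A5 and two molecules of ynone A6 would combine by Michael addition and Claisen condensation to the bis-resorcinol A4.
- Merits: it is the shortest construction of the carbon skeleton, it uses the symmetry fully, and the bridge is present from the start.
- Weak points: each Michael addition creates a quaternary carbon beside the bridge. A5 can fragment by retro-Michael reaction under base. Aromatisation requires loss of an ester from that quaternary carbon. A4 also has four free ring A hydroxyls, of which only the two hindered ones next to the bridge must be methylated, against the steric preference.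
- Comparison: on step count this road is clearly better. The chosen plan sets against it that the oxygen differentiation is built into the ring formation.

**Alternative 3:** The cut is at both C1–chain bonds. Benzophenone A8 would be alkylated twice at its ortho C–H bonds with vinylarene A9 under ruthenium catalysis (Murai reaction) to give ketone A7, which would be deoxygenated and debenzylated.
- Merits: it is the shortest road of all. The carbonyl is both directing group and latent bridge, and each ring has only one ortho C–H bond.
- Weak points: vinylarenes raise a linear-versus-branched question. The methoxy group ortho to the carbonyl can itself be cleaved by the same catalyst. The second alkylation must occur on a ketone already twisted out of plane, and A7 is a tetra-ortho-substituted benzophenone whose reduction to CH2 is not assured.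
- Comparison: if the twofold alkylation worked, this road would be shorter by a wide margin. The chosen plan offers positional certainty from reactions of established type.

Key step: step 14

Remarks on the chemistry: methoxyacetylene (24) is assumed not to be purchasable in usable quality and is made in step 13. ArB stands for 4-(benzyloxy)-3-methoxyphenyl and ArA for 4-(benzyloxy)-2-[2-(ArB)ethyl]-6-methoxyphenyl.

## Route

Step 1
Reactants: 1 4-(benzyloxy)-3-methoxybenzaldehyde
Product: 2 [4-(benzyloxy)-3-methoxyphenyl]methanol
Conditions: NaBH4, MeOH/THF, 0 °C to rt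
Reagents that add atoms: none
Why: Borohydride reduction of an aryl aldehyde; the aryl benzyl ether is inert.

Step 2
Reactants: 2 [4-(benzyloxy)-3-methoxyphenyl]methanol
Product: 3 1-(benzyloxy)-4-(chloromethyl)-2-methoxybenzene
Conditions: SOCl2, CH2Cl2, 0 °C
Reagents that add atoms: thionyl chloride, ClS(Cl)=O
Why: Chlorodehydroxylation of an electron-rich benzylic alcohol through its chlorosulfite; only volatile by-products form.

Step 3
Reactants: 3 1-(benzyloxy)-4-(chloromethyl)-2-methoxybenzene; 4 2,3-dibromoprop-1-ene
Product: 6 2-bromo-4-ArB-but-1-ene, via benzylic Grignard reagent 5 (not isolated)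
Conditions: Mg, THF, 0 °C (slow addition, dilute); then 4, 0 °C to rt
Reagents that add atoms: none
Why: Benzylic Grignard formation followed by allylic substitution on 2,3-dibromopropene, a standard route to 2-bromo-1-alkenes. Direct and transposed attack give the same product and the vinylic bromide does not react.

Step 4
Reactants: 7 methyl 2,4-dihydroxy-6-methylbenzoate (methyl orsellinate)
Product: 8 methyl 4-(benzyloxy)-2-hydroxy-6-methylbenzoate
Conditions: BnBr (1.05 equiv), K2CO3, acetone, reflux
Reagents that add atoms: benzyl bromide, BrCc1ccccc1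
Why: Williamson etherification; the 2-hydroxyl is held in a hydrogen bond to the ester carbonyl, so one equivalent of halide should go to the 4-hydroxyl.

Step 5
Reactants: 8 methyl 4-(benzyloxy)-2-hydroxy-6-methylbenzoate
Product: 9 methyl 4-(benzyloxy)-2-methoxy-6-methylbenzoate
Conditions: MeI, K2CO3, DMF, 40 °C
Reagents that add atoms: iodomethane, CI
Why: Williamson methylation of the remaining chelated phenol in a polar solvent with excess halide.

Step 6
Reactants: 9 methyl 4-(benzyloxy)-2-methoxy-6-methylbenzoate; 3 1-(benzyloxy)-4-(chloromethyl)-2-methoxybenzene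
Product: 11 methyl 4-(benzyloxy)-2-(2-ArB-ethyl)-6-methoxybenzoate (ArA–CO2Me), via lithiated toluate 10 (not isolated)
Conditions: LiN(i-Pr)2 (LDA), THF, −78 °C; then 3, −78 to −40 °C
Reagents that add atoms: none
Why: Lateral lithiation of an ortho-toluate and alkylation with a reactive benzylic chloride; the 2,6-disubstituted ester is hindered toward self-condensation at low temperature.

Step 7
Reactants: 11 ArA–CO2Me
Product: 12 ArA-methanol (ArA–CH2OH)
Conditions: LiAlH4, THF, 0 °C to reflux
Reagents that add atoms: none
Why: Hydride reduction of the hindered aryl ester to the benzylic alcohol; aryl ethers are inert.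

Step 8
Reactants: 12 ArA–CH2OH
Product: 13 ArA-methyl chloride (ArA–CH2Cl)
Conditions: PPh3, N-chlorosuccinimide, THF, −20 to 0 °C; filtered cold and used crude at once
Reagents that add atoms: N-chlorosuccinimide, ClN1C(=O)CCC1=O
Why: Appel-type chlorination through the alkoxyphosphonium salt under neutral conditions, chosen because this 2,4-dialkoxybenzylic chloride ionises easily and should not meet acid.

Step 9
Reactants: 13 ArA–CH2Cl
Product: 15 3-ArA-propanal, via alkylated dimethylhydrazone 14 (not isolated)
Conditions: acetaldehyde N,N-dimethylhydrazone, LiN(i-Pr)2, THF, 0 °C; then 13, −78 to 0 °C; then aq. oxalic acid/Et2O, rt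
Reagents that add atoms: acetaldehyde N,N-dimethylhydrazone, CC=NN(C)C; water, O
Why: Alkylation of a metallated hydrazone (an acetaldehyde enolate equivalent) by the benzylic chloride and mild two-phase hydrolysis. This is a two-carbon homologation that needs no reduction step.

Step 10
Reactants: 15 3-ArA-propanal; 6 2-bromo-4-ArB-but-1-ene
Product: 17 1-ArA-6-ArB-4-methylidenehexan-3-ol (racemic), via alkenyllithium 16 (not isolated)
Conditions: 6, t-BuLi (2 equiv), Et2O, −78 °C; then 15, −78 °C; H2O quench
Reagents that add atoms: none
Why: Bromine–lithium exchange and 1,2-addition of the alkenyllithium to the aldehyde. The carbinol centre forms without control, as a racemate, and is removed in step 11.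

Step 11
Reactants: 17 1-ArA-6-ArB-4-methylidenehexan-3-ol
Product: 18 1-ArA-6-ArB-4-methylidenehexan-3-one
Conditions: Dess–Martin periodinane, CH2Cl2, rt
Reagents that add atoms: none
Why: Dess–Martin oxidation of a secondary allylic alcohol under neutral, non-aqueous conditions that should not isomerise the 1,1-disubstituted alkene.

Step 12
Reactants: 18 1-ArA-6-ArB-4-methylidenehexan-3-one
Product: 21 2-diazo-1-ArA-6-ArB-4-methylidenehexan-3-one, via lithium enolate 19 (not isolated), via trifluoroacetyl diketone 20 (not isolated)
Conditions: LiN(SiMe3)2, THF, −78 °C; CF3CO2CH2CF3; aq. HCl work-up; then MsN3, Et3N, H2O, MeCN, rt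
Reagents that add atoms: methanesulfonyl azide, CS(=O)(=O)N=[N+]=[N-]
Why: Detrifluoroacetylative diazo transfer: the kinetic enolate is trifluoroacetylated and the activated diketone takes the diazo group from the sulfonyl azide with loss of the trifluoroacetyl group. The method suits base-sensitive enones, and only one α-carbon of 18 bears hydrogen.

Step 13
Reactants: 22 2-chloro-1,1-dimethoxyethane
Product: 24 methoxyethyne (methoxyacetylene), via sodium methoxyacetylide 23 (not isolated)
Conditions: NaNH2 (3 equiv), liquid NH3, −33 °C; then cold H2O (brine), −70 °C; distilled into cold ClCH2CH2Cl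
Reagents that add atoms: none
Why: Base-induced loss of methanol and HCl from the chloroacetal, the standard route to alkoxyacetylenes. The product is held as its sodium acetylide until the cold aqueous quench.

Step 14
Reactants: 21 2-diazo-1-ArA-6-ArB-4-methylidenehexan-3-one; 24 methoxyethyne
Product: 29 4-(ArA-methyl)-3-(2-ArB-ethyl)-5-methoxyphenol, via vinylketene 25 (not isolated), via 4-alkenylcyclobutenone 26 (not isolated), via dienylketene 27 (not isolated), via cyclohexa-2,4-dienone 28 (not isolated)
Conditions: 24 (excess), hν (350–365 nm, Pyrex), ClCH2CH2Cl, rt, sealed vessel; then 80 °C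
Reagents that add atoms: none
Why: Irradiation expels N2 from 21 and the alkenyl group migrates from the carbonyl carbon to the diazo carbon (Wolff rearrangement, forming C1–C2), giving vinylketene 25 whose α-carbon carries the bridge. The electrophilic ketene carbon bonds to the nucleophilic unsubstituted carbon of ynol ether 24 and the α-carbon to the methoxy-bearing carbon in a (2+2) cycloaddition (C4–C5 and C2–C3), giving cyclobutenone 26. Four-electron electrocyclic opening of 26 gives dienylketene 27; only the isomer with ketene arm and alkenyl group cis can close, and reversible opening should drain the other isomer through it. Six-electron electrocyclisation of 27 forms C5–C6 and closes the only new ring, the six-membered ring A, as dienone 28, which tautomerises irreversibly to phenol 29. The closest known reaction type is the Danheiser benzannulation in its diazoketone variant with alkoxy- or siloxyacetylenes. No stereocentre is created, and the quaternary centre of 26 is transient. The selectivity needed is regiochemical: the polarity of the ynol ether places the alkyne oxygen at C3 next to the bridge and the ketene oxygen at C5 as the free phenol, and only the alkenyl group can migrate because it is the sole substituent on the carbonyl carbon. Pyrex-filtered light spares the aryl benzyl ethers, and methoxyacetylene has no β-hydrogen and so cannot fragment to ketene on warming.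

Step 15
Reactants: 29 4-(ArA-methyl)-3-(2-ArB-ethyl)-5-methoxyphenol
Product: 30 4,4'-methylenebis{3-[2-(4-hydroxy-3-methoxyphenyl)ethyl]-5-methoxyphenol}
Conditions: H2 (1 atm), Pd/C, EtOAc/MeOH, rt
Reagents that add atoms: none
Why: Hydrogenolysis of the three aryl benzyl ethers under neutral conditions; methyl ethers, bibenzyl chains and the diarylmethane are inert, and acid is avoided.

## Compound list

1 | 4-(benzyloxy)-3-methoxybenzaldehyde | COc1cc(C=O)ccc1OCc1ccccc1 | starting material
2 | [4-(benzyloxy)-3-methoxyphenyl]methanol | COc1cc(CO)ccc1OCc1ccccc1 | intermediate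
3 | 1-(benzyloxy)-4-(chloromethyl)-2-methoxybenzene | COc1cc(CCl)ccc1OCc1ccccc1 | intermediate
4 | 2,3-dibromoprop-1-ene | C=C(Br)CBr | starting material
5 | {[4-(benzyloxy)-3-methoxyphenyl]methyl}magnesium chloride | COc1cc(C[Mg]Cl)ccc1OCc1ccccc1 | intermediate
6 | 1-(benzyloxy)-4-(3-bromobut-3-en-1-yl)-2-methoxybenzene | COc1cc(CCC(Br)=C)ccc1OCc1ccccc1 | intermediate
7 | methyl 2,4-dihydroxy-6-methylbenzoate (methyl orsellinate) | COC(=O)c1c(C)cc(O)cc1O | starting material
8 | methyl 4-(benzyloxy)-2-hydroxy-6-methylbenzoate | COC(=O)c1c(C)cc(OCc2ccccc2)cc1O | intermediate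
9 | methyl 4-(benzyloxy)-2-methoxy-6-methylbenzoate | COC(=O)c1c(C)cc(OCc2ccccc2)cc1OC | intermediate
10 | methyl 4-(benzyloxy)-2-(lithiomethyl)-6-methoxybenzoate | COC(=O)c1c(C[Li])cc(OCc2ccccc2)cc1OC | intermediate
11 | methyl 4-(benzyloxy)-2-{2-[4-(benzyloxy)-3-methoxyphenyl]ethyl}-6-methoxybenzoate | COC(=O)c1c(CCc2ccc(OCc3ccccc3)c(OC)c2)cc(OCc2ccccc2)cc1OC | intermediate
12 | (4-(benzyloxy)-2-{2-[4-(benzyloxy)-3-methoxyphenyl]ethyl}-6-methoxyphenyl)methanol | OCc1c(CCc2ccc(OCc3ccccc3)c(OC)c2)cc(OCc2ccccc2)cc1OC | intermediate
13 | 5-(benzyloxy)-1-{2-[4-(benzyloxy)-3-methoxyphenyl]ethyl}-2-(chloromethyl)-3-methoxybenzene | ClCc1c(CCc2ccc(OCc3ccccc3)c(OC)c2)cc(OCc2ccccc2)cc1OC | intermediate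
14 | 3-ArA-propanal N,N-dimethylhydrazone | CN(C)N=CCCc1c(CCc2ccc(OCc3ccccc3)c(OC)c2)cc(OCc2ccccc2)cc1OC | intermediate
15 | 3-(4-(benzyloxy)-2-{2-[4-(benzyloxy)-3-methoxyphenyl]ethyl}-6-methoxyphenyl)propanal | O=CCCc1c(CCc2ccc(OCc3ccccc3)c(OC)c2)cc(OCc2ccccc2)cc1OC | intermediate
16 | {4-[4-(benzyloxy)-3-methoxyphenyl]but-1-en-2-yl}lithium | [Li]C(=C)CCc1ccc(OCc2ccccc2)c(OC)c1 | intermediate
17 | 1-ArA-6-ArB-4-methylidenehexan-3-ol (racemic) | OC(CCc1c(CCc2ccc(OCc3ccccc3)c(OC)c2)cc(OCc2ccccc2)cc1OC)C(=C)CCc1ccc(OCc2ccccc2)c(OC)c1 | intermediate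
18 | 1-ArA-6-ArB-4-methylidenehexan-3-one | O=C(CCc1c(CCc2ccc(OCc3ccccc3)c(OC)c2)cc(OCc2ccccc2)cc1OC)C(=C)CCc1ccc(OCc2ccccc2)c(OC)c1 | intermediate
19 | lithium 1-ArA-6-ArB-4-methylidenehex-2-en-3-olate | [Li]OC(=CCc1c(CCc2ccc(OCc3ccccc3)c(OC)c2)cc(OCc2ccccc2)cc1OC)C(=C)CCc1ccc(OCc2ccccc2)c(OC)c1 | intermediate
20 | 3-(ArA-methyl)-7-ArB-1,1,1-trifluoro-5-methylideneheptane-2,4-dione | O=C(C(Cc1c(CCc2ccc(OCc3ccccc3)c(OC)c2)cc(OCc2ccccc2)cc1OC)C(=O)C(F)(F)F)C(=C)CCc1ccc(OCc2ccccc2)c(OC)c1 | intermediate
21 | 2-diazo-1-ArA-6-ArB-4-methylidenehexan-3-one | [N-]=[N+]=C(Cc1c(CCc2ccc(OCc3ccccc3)c(OC)c2)cc(OCc2ccccc2)cc1OC)C(=O)C(=C)CCc1ccc(OCc2ccccc2)c(OC)c1 | intermediate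
22 | 2-chloro-1,1-dimethoxyethane (chloroacetaldehyde dimethyl acetal) | COC(CCl)OC | starting material
23 | sodium methoxyethynide | [Na]C#COC | intermediate
24 | methoxyethyne (methoxyacetylene) | COC#C | intermediate
25 | 2-(ArA-methyl)-5-ArB-3-methylidenepent-1-en-1-one (vinylketene) | O=C=C(Cc1c(CCc2ccc(OCc3ccccc3)c(OC)c2)cc(OCc2ccccc2)cc1OC)C(=C)CCc1ccc(OCc2ccccc2)c(OC)c1 | intermediate
26 | 4-(ArA-methyl)-4-(4-ArB-but-1-en-2-yl)-3-methoxycyclobut-2-en-1-one (racemic) | O=C1C=C(OC)C1(Cc1c(CCc2ccc(OCc3ccccc3)c(OC)c2)cc(OCc2ccccc2)cc1OC)C(=C)CCc1ccc(OCc2ccccc2)c(OC)c1 | intermediate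
27 | (3E)-4-(ArA-methyl)-7-ArB-3-methoxy-5-methylidenehepta-1,3-dien-1-one (ketene arm and alkenyl group cis) | O=C=C/C(OC)=C(Cc1c(CCc2ccc(OCc3ccccc3)c(OC)c2)cc(OCc2ccccc2)cc1OC)\C(=C)CCc1ccc(OCc2ccccc2)c(OC)c1 | intermediate
28 | 4-(ArA-methyl)-5-(2-ArB-ethyl)-3-methoxycyclohexa-2,4-dien-1-one | O=C1C=C(OC)C(Cc2c(CCc3ccc(OCc4ccccc4)c(OC)c3)cc(OCc3ccccc3)cc2OC)=C(CCc2ccc(OCc3ccccc3)c(OC)c2)C1 | intermediate
29 | 4-[(4-(benzyloxy)-2-{2-[4-(benzyloxy)-3-methoxyphenyl]ethyl}-6-methoxyphenyl)methyl]-3-{2-[4-(benzyloxy)-3-methoxyphenyl]ethyl}-5-methoxyphenol | COc1cc(O)cc(CCc2ccc(OCc3ccccc3)c(OC)c2)c1Cc1c(CCc2ccc(OCc3ccccc3)c(OC)c2)cc(OCc2ccccc2)cc1OC | intermediate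
30 | 4,4'-methylenebis{3-[2-(4-hydroxy-3-methoxyphenyl)ethyl]-5-methoxyphenol} | COc1cc(CCc2cc(O)cc(OC)c2Cc2c(CCc3ccc(O)c(OC)c3)cc(O)cc2OC)ccc1O | target

## Step count and risks

Total: 15 steps. Longest linear sequence: 11 steps (steps 4 to 12, 14 and 15 from methyl orsellinate 7; the sequence through steps 1, 2 and 6 is equally long).

**Step 14 (key step).** Loss of nitrogen may lead partly to a free ketocarbene that shifts a hydrogen from the neighbouring benzylic CH2 instead of undergoing the Wolff shift. The volatile ynol ether may also be too dilute, so that the vinylketene dimerises or acylates the newly formed phenol. The second problem is met within the step by a sealed vessel, an excess of 24 and, if needed, mild methanolysis of any aryl ester on work-up. The first is a property of the substrate. The fallback gives up ring construction and joins two preformed halves. It sets out from 11 and 13 and comes back at 30.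
- Ester 11 would be saponified (KOH, aq. DMSO, heat) to 4-(benzyloxy)-2-[2-(ArB)ethyl]-6-methoxybenzoic acid F1.
- Ipso-iododecarboxylation (I2, K3PO4, MeCN, heat) would give the aryl iodide F2.
- Zinc insertion into chloride 13 (Zn, LiCl, THF) would give the benzylzinc chloride F3.
- Negishi coupling of F2 and F3 (Pd(OAc)2, SPhos, THF) would give the tetrabenzyl ether F4.
- Hydrogenolysis as in step 15 would give 30.

**Step 8 (with the use of 13 in step 9).** The chloride ionises readily, and self-alkylation of its electron-rich rings during formation, concentration or a slow alkylation would consume it. The fallback avoids any benzylic halide. It sets out from 12 and comes back at 15.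
- Oxidation of 12 (MnO2, CH2Cl2) would give the benzaldehyde F5.
- Horner–Wadsworth–Emmons reaction with trimethyl phosphonoacetate (NaH, THF) would give the methyl (E)-cinnamate F6.
- Conjugate reduction with Mg in MeOH, which leaves benzyl ethers alone, would give the methyl 3-arylpropanoate F7.
- Reduction with i-Bu2AlH (toluene, −78 °C) would give 15.

**Step 3.** Homocoupling during formation of the electron-rich benzylic Grignard reagent 5 would lower the supply of bromide 6. The fallback replaces steps 3 and 10 by a Nozaki–Hiyama–Kishi coupling. It sets out from 15 and comes back at 17.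
- Purchased zingerone F8 would be benzylated (BnBr, K2CO3, acetone) to the ketone F9.
- The kinetic enolate (KN(SiMe3)2, THF, −78 °C) would be trapped with PhNTf2 as the terminal enol triflate F10.
- F10 would be coupled with aldehyde 15 (CrCl2, catalytic NiCl2, DMF, rt) to give 17.

## Further compounds

F1 | step 14 | 4-(benzyloxy)-2-{2-[4-(benzyloxy)-3-methoxyphenyl]ethyl}-6-methoxybenzoic acid | OC(=O)c1c(CCc2ccc(OCc3ccccc3)c(OC)c2)cc(OCc2ccccc2)cc1OC
F2 | step 14 | 5-(benzyloxy)-1-{2-[4-(benzyloxy)-3-methoxyphenyl]ethyl}-2-iodo-3-methoxybenzene | Ic1c(CCc2ccc(OCc3ccccc3)c(OC)c2)cc(OCc2ccccc2)cc1OC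
F3 | step 14 | [(4-(benzyloxy)-2-{2-[4-(benzyloxy)-3-methoxyphenyl]ethyl}-6-methoxyphenyl)methyl]zinc chloride | Cl[Zn]Cc1c(CCc2ccc(OCc3ccccc3)c(OC)c2)cc(OCc2ccccc2)cc1OC
F4 | step 14 | bis(4-(benzyloxy)-2-{2-[4-(benzyloxy)-3-methoxyphenyl]ethyl}-6-methoxyphenyl)methane | COc1cc(OCc2ccccc2)cc(CCc2ccc(OCc3ccccc3)c(OC)c2)c1Cc1c(CCc2ccc(OCc3ccccc3)c(OC)c2)cc(OCc2ccccc2)cc1OC
F5 | step 8 | 4-(benzyloxy)-2-{2-[4-(benzyloxy)-3-methoxyphenyl]ethyl}-6-methoxybenzaldehyde | O=Cc1c(CCc2ccc(OCc3ccccc3)c(OC)c2)cc(OCc2ccccc2)cc1OC
F6 | step 8 | methyl (2E)-3-(4-(benzyloxy)-2-{2-[4-(benzyloxy)-3-methoxyphenyl]ethyl}-6-methoxyphenyl)prop-2-enoate | COC(=O)/C=C/c1c(CCc2ccc(OCc3ccccc3)c(OC)c2)cc(OCc2ccccc2)cc1OC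
F7 | step 8 | methyl 3-(4-(benzyloxy)-2-{2-[4-(benzyloxy)-3-methoxyphenyl]ethyl}-6-methoxyphenyl)propanoate | COC(=O)CCc1c(CCc2ccc(OCc3ccccc3)c(OC)c2)cc(OCc2ccccc2)cc1OC
F8 | step 3 | 4-(4-hydroxy-3-methoxyphenyl)butan-2-one (zingerone; purchased) | CC(=O)CCc1ccc(O)c(OC)c1
F9 | step 3 | 4-[4-(benzyloxy)-3-methoxyphenyl]butan-2-one | CC(=O)CCc1ccc(OCc2ccccc2)c(OC)c1
F10 | step 3 | 4-[4-(benzyloxy)-3-methoxyphenyl]but-1-en-2-yl trifluoromethanesulfonate | C=C(CCc1ccc(OCc2ccccc2)c(OC)c1)OS(=O)(=O)C(F)(F)F
A1 | alternative 1 | tetrakis(triisopropylsilyl) ether of the target | COc1cc(CCc2cc(O[Si](C(C)C)(C(C)C)C(C)C)cc(OC)c2Cc2c(CCc3ccc(O[Si](C(C)C)(C(C)C)C(C)C)c(OC)c3)cc(O[Si](C(C)C)(C(C)C)C(C)C)cc2OC)ccc1O[Si](C(C)C)(C(C)C)C(C)C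
A2 | alternative 1 | bis(1,3-dioxoisoindolin-2-yl) 3,3'-{methylenebis[3-methoxy-5-(triisopropylsilyloxy)-2,1-phenylene]}dipropanoate | COc1cc(O[Si](C(C)C)(C(C)C)C(C)C)cc(CCC(=O)ON2C(=O)c3ccccc3C2=O)c1Cc1c(CCC(=O)ON2C(=O)c3ccccc3C2=O)cc(O[Si](C(C)C)(C(C)C)C(C)C)cc1OC
A3 | alternative 1 | (4-iodo-2-methoxyphenoxy)triisopropylsilane | COc1cc(I)ccc1O[Si](C(C)C)(C(C)C)C(C)C
A4 | alternative 2 | 4,4'-methylenebis(5-{2-[4-(benzyloxy)-3-methoxyphenyl]ethyl}benzene-1,3-diol) | Oc1cc(O)c(Cc2c(O)cc(O)cc2CCc2ccc(OCc3ccccc3)c(OC)c2)c(CCc2ccc(OCc3ccccc3)c(OC)c2)c1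
A5 | alternative 2 | tetramethyl propane-1,1,3,3-tetracarboxylate | COC(=O)C(CC(C(=O)OC)C(=O)OC)C(=O)OC
A6 | alternative 2 | 6-[4-(benzyloxy)-3-methoxyphenyl]hex-3-yn-2-one | CC(=O)C#CCCc1ccc(OCc2ccccc2)c(OC)c1
A7 | alternative 3 | bis(4-benzyloxy-2-{2-[4-(benzyloxy)-3-methoxyphenyl]ethyl}-6-methoxyphenyl)methanone | COc1cc(OCc2ccccc2)cc(CCc2ccc(OCc3ccccc3)c(OC)c2)c1C(=O)c1c(CCc2ccc(OCc3ccccc3)c(OC)c2)cc(OCc2ccccc2)cc1OC
A8 | alternative 3 | bis[4-(benzyloxy)-2-methoxyphenyl]methanone | COc1cc(OCc2ccccc2)ccc1C(=O)c1ccc(OCc2ccccc2)cc1OC
A9 | alternative 3 | 1-(benzyloxy)-4-ethenyl-2-methoxybenzene | C=Cc1ccc(OCc2ccccc2)c(OC)c1
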